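**Plan**

Germacrane locants are used throughout: C1 ketone, C2=C3 furanone alkene, C4 (methyl C15), C5, C6 (lactone O), C7, C8 (ester O), C9, C10 (methyl C14, ring O), C11=C13 methylene, C12 lactone C=O.
Retrosynthesis: remove the C8 ester (acid 28), then cut the lactone at C6–C7 and C11–C12 (with C12–O) to formyl allene 21 plus CO. Open the furanone at C3–O to hydroxy ynone 18, and cut C1–C2 into alkyne 15 and dioxolanone 10.
Forward: 10 (C1, C7–C11, C13, C14) comes from (R)-citramalic acid and 15 (C2–C6, C15) from crotonaldehyde; they are joined at C1–C2. The furanone ring (O, C3, C2, C1, C10) is closed first, then one carbonylative [2+2+1] closes the nine-membered oxa-bridged ring (the ten-membered carbocycle) and the lactone together; the side chain goes on last.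
Enabling feature: the ring O–C6–C7–C11(=C13)–C12(=O) is the sum of an aldehyde (C6=O), the inner π-bond of a terminal allene (C7=C11=C13) and CO (C12). The flat furanone holds the arms C4–C5–C6 and C9–C8–C7 in a 1,3-relationship across its oxygen, so C6 and C7 can meet.
Stereochemistry: C10 is bought (citramalic acid); C8 and C4 are set by catalysts (transfer hydrogenation, conjugate alkynylation). C6 and C7 arise together in the key step by relay from C8 and the ring; the side-chain centre is bought (bromo acid 24).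

Key step: step 12

Assumption: acid 24 and both antipodes of the ligands in steps 3 and 7 are taken as purchasable; the sense of induction in steps 3 and 7 follows the usual models, and the mirror-image ligand would be used if either proved opposite.

**Route**

Step 1
Reactants: 1 (R)-citramalic acid
Product: 2 2-[(4R)-2,2,4-trimethyl-5-oxo-1,3-dioxolan-4-yl]acetic acid
Conditions: 2,2-dimethoxypropane, TsOH·H2O (cat.), rt
Reagents that add atoms: 2,2-dimethoxypropane, COC(C)(C)OC
Why: Acid-catalysed acetonide (1,3-dioxolan-4-one) formation takes the α-hydroxy acid unit because the five-membered ring forms in preference to a six-membered one with the β-carboxyl; C10 is not touched.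

Step 2
Reactants: 2 2-[(4R)-2,2,4-trimethyl-5-oxo-1,3-dioxolan-4-yl]acetic acid; 3 ethynyltrimethylsilane
Product: 5 (5R)-2,2,5-trimethyl-5-[2-oxo-4-(trimethylsilyl)but-3-yn-1-yl]-1,3-dioxolan-4-one, via acid chloride 4 (not isolated)
Conditions: (COCl)2, DMF (cat.), CH2Cl2, 0 °C to rt, evaporate; then 3, PdCl2(PPh3)2 (2 mol %), CuI (4 mol %), Et3N (1.1 equiv), THF, rt
Reagents that add atoms: none
Why: Acid chloride formation and acyl Sonogashira coupling give the alkynyl ketone under near-neutral conditions that the dioxolanone tolerates; no stereocenter is made.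

Step 3
Reactants: 5 (5R)-2,2,5-trimethyl-5-[2-oxo-4-(trimethylsilyl)but-3-yn-1-yl]-1,3-dioxolan-4-one
Product: 6 (5R)-5-[(2S)-2-hydroxy-4-(trimethylsilyl)but-3-yn-1-yl]-2,2,5-trimethyl-1,3-dioxolan-4-one
Conditions: Ru[(S,S)-TsDPEN](p-cymene) (1 mol %), i-PrOH, rt
Reagents that add atoms: none
Why: Noyori asymmetric transfer hydrogenation of an alkynyl ketone: the catalyst tells the alkynyl from the alkyl flank and should set C8 as S under catalyst control, whatever the configuration at C10.

Step 4
Reactants: 6 (5R)-5-[(2S)-2-hydroxy-4-(trimethylsilyl)but-3-yn-1-yl]-2,2,5-trimethyl-1,3-dioxolan-4-one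
Product: 7 (5R)-5-[(2S)-2-(tert-butyldimethylsilyloxy)-4-(trimethylsilyl)but-3-yn-1-yl]-2,2,5-trimethyl-1,3-dioxolan-4-one
Conditions: TBSOTf, 2,6-lutidine, CH2Cl2, −78 to 0 °C
Reagents that add atoms: tert-butyldimethylsilyl trifluoromethanesulfonate, CC(C)(C)[Si](C)(C)OS(=O)(=O)C(F)(F)F
Why: Silyl ether formation caps the C8 hydroxyl before it can translactonise onto the dioxolanone and installs the bulky group that later screens one allene face.

Step 5
Reactants: 7 (5R)-5-[(2S)-2-(tert-butyldimethylsilyloxy)-4-(trimethylsilyl)but-3-yn-1-yl]-2,2,5-trimethyl-1,3-dioxolan-4-one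
Product: 8 (5R)-5-[(2S)-2-(tert-butyldimethylsilyloxy)but-3-yn-1-yl]-2,2,5-trimethyl-1,3-dioxolan-4-one
Conditions: AgNO3 (0.1 equiv), acetone–H2O (4:1), rt
Reagents that add atoms: none
Why: Silver-catalysed protiodesilylation removes the alkynyl silyl group under neutral conditions, so the TBS ether and the base-sensitive dioxolanone stay intact.

Step 6
Reactants: 8 (5R)-5-[(2S)-2-(tert-butyldimethylsilyloxy)but-3-yn-1-yl]-2,2,5-trimethyl-1,3-dioxolan-4-one
Product: 10 (5R)-5-[(2S)-2-(tert-butyldimethylsilyloxy)penta-3,4-dien-1-yl]-2,2,5-trimethyl-1,3-dioxolan-4-one, via propargylic amine 9 (not isolated)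
Conditions: (CH2O)n (2.5 equiv), CuI (0.5 equiv), Cy2NH (1.8 equiv), 1,4-dioxane, 100 °C
Reagents that add atoms: paraformaldehyde (as formaldehyde), C=O
Why: Crabbé homologation: the copper acetylide Mannich reaction gives propargylic amine 9, whose copper-assisted 1,5-hydride shift and fragmentation delivers the terminal allene (C13 from formaldehyde) without touching C8.

Step 7
Reactants: 11 (E)-crotonaldehyde; 12 ethynyltriisopropylsilane
Product: 13 (3S)-3-methyl-5-(triisopropylsilyl)pent-4-ynal
Conditions: [Rh(OAc)(C2H4)2]2 (2.5 mol %), (R)-DTBM-SEGPHOS (5.5 mol %), MeOH, 40 °C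
Reagents that add atoms: none
Why: Rhodium-catalysed asymmetric conjugate alkynylation of an enal with a bulky silylacetylene: the chiral bisphosphine–alkynylrhodium species adds to one enantioface of the enal and should set C4 as S.

Step 8
Reactants: 13 (3S)-3-methyl-5-(triisopropylsilyl)pent-4-ynal
Product: 14 [(3S)-5,5-dimethoxy-3-methylpent-1-yn-1-yl]triisopropylsilane
Conditions: HC(OMe)3, TsOH·H2O (cat.), MeOH, rt
Reagents that add atoms: trimethyl orthoformate, COC(OC)OC
Why: Acid-catalysed acetalisation masks the future C6 aldehyde for the organolithium step; C4 is β to the carbonyl and is not at risk.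

Step 9
Reactants: 14 [(3S)-5,5-dimethoxy-3-methylpent-1-yn-1-yl]triisopropylsilane
Product: 15 (3S)-5,5-dimethoxy-3-methylpent-1-yne
Conditions: TBAF, THF, 0 °C to rt
Reagents that add atoms: none
Why: Fluoride-mediated C-desilylation frees the terminal alkyne; the acetal is inert to fluoride.

Step 10
Reactants: 15 (3S)-5,5-dimethoxy-3-methylpent-1-yne; 10 (5R)-5-[(2S)-2-(tert-butyldimethylsilyloxy)penta-3,4-dien-1-yl]-2,2,5-trimethyl-1,3-dioxolan-4-one
Product: 18 (3S,7R,9S)-9-(tert-butyldimethylsilyloxy)-7-hydroxy-1,1-dimethoxy-3,7-dimethyldodeca-10,11-dien-4-yn-6-one, via lithium acetylide 16 (not isolated), via lithium hemiketal alkoxide 17 (not isolated)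
Conditions: 15, n-BuLi (1.0 equiv), THF, −78 °C; then 10, −78 °C; sat. aq. NH4Cl at −78 °C
Reagents that add atoms: none
Why: Acylation of a lithium acetylide by a 1,3-dioxolan-4-one (an acetonide-activated α-hydroxy acid without α-hydrogen): adduct 17 is held as a cyclic lithium hemiketal at −78 °C, which prevents a second addition, and gives the ynone, its free tertiary hydroxyl and acetone on quenching.

Step 11
Reactants: 18 (3S,7R,9S)-9-(tert-butyldimethylsilyloxy)-7-hydroxy-1,1-dimethoxy-3,7-dimethyldodeca-10,11-dien-4-yn-6-one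
Product: 21 (3S)-3-{(5R)-5-[(2S)-2-(tert-butyldimethylsilyloxy)penta-3,4-dien-1-yl]-5-methyl-4-oxo-4,5-dihydrofuran-2-yl}butanal, via diethylamino enone 19 (not isolated), via furanone acetal 20 (not isolated)
Conditions: Et2NH (3 equiv), EtOH, rt; evaporate; then PPTS (0.2 equiv), acetone–H2O (9:1), 45 °C
Reagents that add atoms: water, O
Why: Conjugate addition of the amine to the ynone and 5-exo-trig addition–elimination by the C10 hydroxyl (the classical α'-hydroxy ynone to 3(2H)-furanone cyclisation) close the furanone without a π-acidic metal that would engage the allene, and buffered acetal hydrolysis then frees the C6 aldehyde while the TBS ether survives.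

Step 12
Reactants: 21 (3S)-3-{(5R)-5-[(2S)-2-(tert-butyldimethylsilyloxy)penta-3,4-dien-1-yl]-5-methyl-4-oxo-4,5-dihydrofuran-2-yl}butanal
Product: 22 (4S,6R,7S,8S,10R)-8-(tert-butyldimethylsilyloxy)-1-oxo-3,10-epoxygermacra-2,11(13)-dien-12,6-olide
Conditions: Ru3(CO)12 (10 mol %), CO (20 atm), 1,4-dioxane (0.003 M, slow addition of 21), 120 °C
Reagents that add atoms: carbon monoxide, [C-]#[O+]
Why: Proposed new method: zerovalent ruthenium carbonyl binds the aldehyde C6=O and the inner allene bond C7=C11, oxidative cyclisation joins C6 to C7 to give an oxaruthenacyclopentane whose Ru–C11 carbon carries the exocyclic C11=C13 methylene, CO inserts into Ru–C11 (making C11–C12) and acyl–alkoxide reductive elimination (C12–O) releases lactone and catalyst, so the ring-forming C–C bond is made much as in an intramolecular allylmetal addition to an aldehyde. The closest known reaction is the Ru3(CO)12- or Mo(CO)6-mediated cyclocarbonylation of allenyl aldehydes to fused α-methylene-γ-butyrolactones (allenic hetero-Pauson–Khand reaction), shown for five- and six-membered ring formation; closing a medium ring with it is the untested part. Two rings close: the nine-membered oxacycle O–C3–C4–C5–C6–C7–C8–C9–C10 (which completes the ten-membered carbocycle C1–C10 and the 11-oxabicyclo[6.2.1]undecene core) by the C6–C7 bond in exo mode at both π-bonds (9-exo-trig at C6, the C7=C11 bond staying outside the ring), and the γ-lactone O–C6–C7–C11–C12 as the five-membered ring of the [2+2+1] by C–O reductive elimination. C7 is controlled by C8: in the reactive conformer C8–H eclipses the allene and the C8–O bond lies anti to the forming bond (Felkin–Anh-like), so the OTBS group screens one face and the C9 tether can only bring C6 to the other, which gives 7S; C6 is controlled by the ring, since in a metallacycle fused to a nine-membered ring the arms C5 and C8 should lie anti across the new bond, which gives the 6,7-trans lactone (6R). The step needs bond formation at C7 and not at C13, ring closure and not oligomerisation, and an untouched furanone; it relies on the furanone ring fixing C4 and C9 in a 1,3-relationship across the ring oxygen so that C6 and C7 are near, on the shorter path to C7, on slow addition at high dilution under CO pressure, and on the low reactivity of the electron-poor trisubstituted C2=C3 bond.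

Step 13
Reactants: 22 (4S,6R,7S,8S,10R)-8-(tert-butyldimethylsilyloxy)-1-oxo-3,10-epoxygermacra-2,11(13)-dien-12,6-olide
Product: 23 (4S,6R,7R,8S,10R)-8-hydroxy-1-oxo-3,10-epoxygermacra-2,11(13)-dien-12,6-olide
Conditions: HF·pyridine, pyridine, THF, 0 °C to rt
Reagents that add atoms: none
Why: Fluoride cleavage of the secondary silyl ether under non-basic conditions that the α-methylene lactone tolerates; no bond to a stereocenter is broken (only the formal C7 descriptor changes).

Step 14
Reactants: 24 (S)-3-bromo-2-hydroxy-2-methylpropanoic acid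
Product: 26 (R)-2,3-dihydroxy-2-methylpropanoic acid, via potassium 2-methylglycidate 25 (not isolated)
Conditions: KOH (3 equiv), H2O, 80 °C; then aq. HCl to pH 1, evaporate, extract with acetone
Reagents that add atoms: potassium hydroxide, [K+].[OH-]
Why: Intramolecular Williamson closure to glycidate 25 and SN2 opening by hydroxide at the unhindered CH2 replace bromine by hydroxyl without touching the quaternary stereocenter (the descriptor changes from S to R only because the CIP priorities change).

Step 15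
Reactants: 26 (R)-2,3-dihydroxy-2-methylpropanoic acid
Product: 27 methyl (4R)-2,2,4-trimethyl-1,3-dioxolane-4-carboxylate
Conditions: 2,2-dimethoxypropane, MeOH, TsOH·H2O (cat.), 50 °C
Reagents that add atoms: 2,2-dimethoxypropane, COC(C)(C)OC; methanol, CO
Why: One-pot Fischer esterification and acetonide formation, as practised on tartaric acid, protects both hydroxyls as a compact dioxolane.

Step 16
Reactants: 27 methyl (4R)-2,2,4-trimethyl-1,3-dioxolane-4-carboxylate
Product: 28 (4R)-2,2,4-trimethyl-1,3-dioxolane-4-carboxylic acid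
Conditions: LiOH·H2O, THF–H2O, 0 °C to rt; then 1 M HCl to pH 3 at 0 °C
Reagents that add atoms: lithium hydroxide, [Li+].[OH-]
Why: Saponification of the methyl ester; the acetonide is stable to base and to the brief cold acidification.

Step 17
Reactants: 28 (4R)-2,2,4-trimethyl-1,3-dioxolane-4-carboxylic acid; 23 (4S,6R,7R,8S,10R)-8-hydroxy-1-oxo-3,10-epoxygermacra-2,11(13)-dien-12,6-olide
Product: 30 (4S,6R,7S,8S,10R)-1-oxo-3,10-epoxygermacra-2,11(13)-dien-12,6-olid-8-yl (4R)-2,2,4-trimethyl-1,3-dioxolane-4-carboxylate, via mixed anhydride 29 (not isolated)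
Conditions: 28, 2,4,6-trichlorobenzoyl chloride, Et3N, toluene, rt; then 23, DMAP, toluene, rt to 40 °C
Reagents that add atoms: none
Why: Yamaguchi esterification through mixed anhydride 29 suits a hindered secondary alcohol and an α-quaternary acid; the C8–O bond is not broken, so C8 keeps its configuration.

Step 18
Reactants: 30 (4S,6R,7S,8S,10R)-1-oxo-3,10-epoxygermacra-2,11(13)-dien-12,6-olid-8-yl (4R)-2,2,4-trimethyl-1,3-dioxolane-4-carboxylate
Product: 31 (4S,6R,7S,8S,10R)-8-[(2R)-2,3-dihydroxy-2-methylpropanoyloxy]-1-oxo-3,10-epoxygermacra-2,11(13)-dien-12,6-olide (target)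
Conditions: TFA–H2O (9:1), CH2Cl2, 0 °C
Reagents that add atoms: none
Why: Aqueous acid hydrolysis of the acetonide frees the diol; lactone, furanone and the tertiary-alkyl ester should survive brief cold acid.

**Compound list**

1 | (R)-citramalic acid, (2R)-2-hydroxy-2-methylbutanedioic acid | OC(=O)[C@@](C)(CC(=O)O)O | starting material
2 | 2-[(4R)-2,2,4-trimethyl-5-oxo-1,3-dioxolan-4-yl]acetic acid | O=C1[C@@](C)(CC(=O)O)OC(C)(C)O1 | intermediate
3 | ethynyltrimethylsilane | C#C[Si](C)(C)C | starting material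
4 | 2-[(4R)-2,2,4-trimethyl-5-oxo-1,3-dioxolan-4-yl]acetyl chloride | O=C1[C@@](C)(CC(=O)Cl)OC(C)(C)O1 | intermediate
5 | (5R)-2,2,5-trimethyl-5-[2-oxo-4-(trimethylsilyl)but-3-yn-1-yl]-1,3-dioxolan-4-one | O=C1[C@@](C)(CC(=O)C#C[Si](C)(C)C)OC(C)(C)O1 | intermediate
6 | (5R)-5-[(2S)-2-hydroxy-4-(trimethylsilyl)but-3-yn-1-yl]-2,2,5-trimethyl-1,3-dioxolan-4-one | O=C1[C@@](C)(C[C@H](O)C#C[Si](C)(C)C)OC(C)(C)O1 | intermediate
7 | (5R)-5-[(2S)-2-(tert-butyldimethylsilyloxy)-4-(trimethylsilyl)but-3-yn-1-yl]-2,2,5-trimethyl-1,3-dioxolan-4-one | O=C1[C@@](C)(C[C@H](O[Si](C)(C)C(C)(C)C)C#C[Si](C)(C)C)OC(C)(C)O1 | intermediate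
8 | (5R)-5-[(2S)-2-(tert-butyldimethylsilyloxy)but-3-yn-1-yl]-2,2,5-trimethyl-1,3-dioxolan-4-one | O=C1[C@@](C)(C[C@H](O[Si](C)(C)C(C)(C)C)C#C)OC(C)(C)O1 | intermediate
9 | (5R)-5-[(2S)-2-(tert-butyldimethylsilyloxy)-5-(dicyclohexylamino)pent-3-yn-1-yl]-2,2,5-trimethyl-1,3-dioxolan-4-one | O=C1[C@@](C)(C[C@H](O[Si](C)(C)C(C)(C)C)C#CCN(C2CCCCC2)C2CCCCC2)OC(C)(C)O1 | intermediate
10 | (5R)-5-[(2S)-2-(tert-butyldimethylsilyloxy)penta-3,4-dien-1-yl]-2,2,5-trimethyl-1,3-dioxolan-4-one | O=C1[C@@](C)(C[C@H](O[Si](C)(C)C(C)(C)C)C=C=C)OC(C)(C)O1 | intermediate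
11 | (E)-crotonaldehyde | C/C=C/C=O | starting material
12 | ethynyltriisopropylsilane | C#C[Si](C(C)C)(C(C)C)C(C)C | starting material
13 | (3S)-3-methyl-5-(triisopropylsilyl)pent-4-ynal | O=CC[C@H](C)C#C[Si](C(C)C)(C(C)C)C(C)C | intermediate
14 | [(3S)-5,5-dimethoxy-3-methylpent-1-yn-1-yl]triisopropylsilane | COC(OC)C[C@H](C)C#C[Si](C(C)C)(C(C)C)C(C)C | intermediate
15 | (3S)-5,5-dimethoxy-3-methylpent-1-yne | COC(OC)C[C@H](C)C#C | intermediate
16 | lithium (3S)-5,5-dimethoxy-3-methylpent-1-yn-1-ide | COC(OC)C[C@H](C)C#C[Li] | intermediate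
17 | lithium (5R)-5-[(2S)-2-(tert-butyldimethylsilyloxy)penta-3,4-dien-1-yl]-4-[(3S)-5,5-dimethoxy-3-methylpent-1-yn-1-yl]-2,2,5-trimethyl-1,3-dioxolan-4-olate (both epimers at the hemiketal carbon) | COC(OC)C[C@H](C)C#CC1([O-])[C@@](C)(C[C@H](O[Si](C)(C)C(C)(C)C)C=C=C)OC(C)(C)O1.[Li+] | intermediate
18 | (3S,7R,9S)-9-(tert-butyldimethylsilyloxy)-7-hydroxy-1,1-dimethoxy-3,7-dimethyldodeca-10,11-dien-4-yn-6-one | COC(OC)C[C@H](C)C#CC(=O)[C@@](C)(C[C@H](O[Si](C)(C)C(C)(C)C)C=C=C)O | intermediate
19 | (3S,4E,7R,9S)-9-(tert-butyldimethylsilyloxy)-4-(diethylamino)-7-hydroxy-1,1-dimethoxy-3,7-dimethyldodeca-4,10,11-trien-6-one | COC(OC)C[C@H](C)/C(N(CC)CC)=C\C(=O)[C@@](C)(C[C@H](O[Si](C)(C)C(C)(C)C)C=C=C)O | intermediate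
20 | (2R)-2-[(2S)-2-(tert-butyldimethylsilyloxy)penta-3,4-dien-1-yl]-5-[(2S)-4,4-dimethoxybutan-2-yl]-2-methylfuran-3(2H)-one | COC(OC)C[C@H](C)C1=CC(=O)[C@@](C)(C[C@H](O[Si](C)(C)C(C)(C)C)C=C=C)O1 | intermediate
21 | (3S)-3-{(5R)-5-[(2S)-2-(tert-butyldimethylsilyloxy)penta-3,4-dien-1-yl]-5-methyl-4-oxo-4,5-dihydrofuran-2-yl}butanal | O=CC[C@H](C)C1=CC(=O)[C@@](C)(C[C@H](O[Si](C)(C)C(C)(C)C)C=C=C)O1 | intermediate
22 | (4S,6R,7S,8S,10R)-8-(tert-butyldimethylsilyloxy)-1-oxo-3,10-epoxygermacra-2,11(13)-dien-12,6-olide | C=C1C(=O)O[C@@H]2C[C@H](C)C3=CC(=O)[C@@](C)(C[C@H](O[Si](C)(C)C(C)(C)C)[C@@H]12)O3 | intermediate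
23 | (4S,6R,7R,8S,10R)-8-hydroxy-1-oxo-3,10-epoxygermacra-2,11(13)-dien-12,6-olide (same spatial arrangement as 22) | C=C1C(=O)O[C@@H]2C[C@H](C)C3=CC(=O)[C@@](C)(C[C@H](O)[C@@H]12)O3 | intermediate
24 | (S)-3-bromo-2-hydroxy-2-methylpropanoic acid | OC(=O)[C@](C)(O)CBr | starting material
25 | potassium (R)-2-methyloxirane-2-carboxylate | [O-]C(=O)[C@]1(C)OC1.[K+] | intermediate
26 | (R)-2,3-dihydroxy-2-methylpropanoic acid | OC(=O)[C@](C)(O)CO | intermediate
27 | methyl (4R)-2,2,4-trimethyl-1,3-dioxolane-4-carboxylate | COC(=O)[C@]1(C)OC(C)(C)OC1 | intermediate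
28 | (4R)-2,2,4-trimethyl-1,3-dioxolane-4-carboxylic acid | OC(=O)[C@]1(C)OC(C)(C)OC1 | intermediate
29 | (4R)-2,2,4-trimethyl-1,3-dioxolane-4-carboxylic 2,4,6-trichlorobenzoic anhydride | O=C(OC(=O)[C@]1(C)OC(C)(C)OC1)c1c(Cl)cc(Cl)cc1Cl | intermediate
30 | (4S,6R,7S,8S,10R)-1-oxo-3,10-epoxygermacra-2,11(13)-dien-12,6-olid-8-yl (4R)-2,2,4-trimethyl-1,3-dioxolane-4-carboxylate | C=C1C(=O)O[C@@H]2C[C@H](C)C3=CC(=O)[C@@](C)(C[C@H](OC(=O)[C@]4(C)OC(C)(C)OC4)[C@@H]12)O3 | intermediate
31 | (4S,6R,7S,8S,10R)-8-[(2R)-2,3-dihydroxy-2-methylpropanoyloxy]-1-oxo-3,10-epoxygermacra-2,11(13)-dien-12,6-olide | C=C1C(=O)O[C@@H]2C[C@H](C)C3=CC(=O)[C@@](C)(C[C@H](OC(=O)[C@](C)(O)CO)[C@@H]12)O3 | target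

**Count and risks**

Total step count: 18. Longest linear sequence: 12 steps (steps 1–6, 10–13, 17, 18).

Step 12 (the proposed new method). The ring-closing oxidative cyclisation may be slower than intermolecular coupling or thermal allene isomerisation. Bond formation may also occur at C13 instead of C7, and facial selectivity at C6 and C7 may be poor. The fallback makes the two bonds one after the other with known reaction types and sets out from 21. One equivalent of Br2 (CH2Cl2, −78 °C) should add across the allene to give the allylic dibromide (3S)-3-{(5R)-5-[(2S,3E)-4,5-dibromo-2-(tert-butyldimethylsilyloxy)pent-3-en-1-yl]-5-methyl-4-oxo-4,5-dihydrofuran-2-yl}butanal F1; its allylic isomer would give the same allylmetal. CrCl2 (divalent chromium, excess, THF, high dilution) inserts into the allylic C–Br bond only, and the resulting 2-bromoallyl chromium species adds through C7 to the aldehyde in an intramolecular Nozaki–Hiyama allylation. This should be anti-selective through a chair transition state, which corresponds to the 6,7-trans relationship, and gives the macrocyclic bromo alcohol F2. F2 is the lactone-opened relative of 22, with a hydroxyl on C6 and a 1-bromovinyl group (C11(Br)=C13H2) on C7. Carbonylative lactonisation of this vinyl bromide alcohol (Pd(PPh3)4 as zerovalent palladium catalyst, CO 1 atm, Et3N, MeCN, 60 °C) then forms C11–C12 and C12–O, and the route is rejoined at 22.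

Step 10. The tetrahedral adduct may collapse before the quench, so that a second acetylide adds to the liberated ynone, or addition to the hindered carbonyl may stall. The fallback sets out from 10. Aminolysis of the dioxolanone with MeNH(OMe)·HCl and i-PrMgCl (THF, −20 °C) gives, with loss of acetone, the Weinreb amide (2R,4S)-4-(tert-butyldimethylsilyloxy)-2-hydroxy-N-methoxy-N,2-dimethylhepta-5,6-dienamide F3. After deprotonation of its tertiary hydroxyl with one equivalent of i-PrMgCl, lithium acetylide 16 adds once (stable chelated adduct), and work-up returns the route at 18.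

Step 6. The hot amine medium may open the dioxolanone by aminolysis or hydrolysis, or the fragmentation of the propargylic amine may stay incomplete. The fallback brings in the allene as a unit at low temperature and sets out from 2, replacing steps 2–6. BH3·SMe2 (THF, 0 °C) reduces the free acid to the alcohol (5R)-5-(2-hydroxyethyl)-2,2,5-trimethyl-1,3-dioxolan-4-one F4. Dess–Martin periodinane gives the aldehyde 2-[(4R)-2,2,4-trimethyl-5-oxo-1,3-dioxolan-4-yl]acetaldehyde F5. A reagent-controlled allenylation follows: a B-propargyl diazaborolidine is made from allenyltributylstannane and the B-bromo diazaborolidine of N,N'-bis(p-toluenesulfonyl)-1,2-diphenylethane-1,2-diamine, in the antipode that gives the S carbinol (CH2Cl2, −78 °C). It adds through its alkyne terminus to give the allenyl carbinol (5R)-5-[(2S)-2-hydroxypenta-3,4-dien-1-yl]-2,2,5-trimethyl-1,3-dioxolan-4-one F6. Silylation (TBSOTf, 2,6-lutidine) returns the route at 10.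

Further compounds
F1 | step 12 | (3S)-3-{(5R)-5-[(2S,3E)-4,5-dibromo-2-(tert-butyldimethylsilyloxy)pent-3-en-1-yl]-5-methyl-4-oxo-4,5-dihydrofuran-2-yl}butanal | O=CC[C@H](C)C1=CC(=O)[C@@](C)(C[C@H](O[Si](C)(C)C(C)(C)C)/C=C(/Br)CBr)O1
F2 | step 12 | macrocyclic bromo alcohol, lactone-opened relative of 22 with OH on C6 and a 1-bromovinyl group on C7 (configurations as in 22) | C=C(Br)[C@H]1[C@H](O)C[C@H](C)C2=CC(=O)[C@@](C)(C[C@@H]1O[Si](C)(C)C(C)(C)C)O2
F3 | step 10 | (2R,4S)-4-(tert-butyldimethylsilyloxy)-2-hydroxy-N-methoxy-N,2-dimethylhepta-5,6-dienamide | CON(C)C(=O)[C@@](C)(C[C@H](O[Si](C)(C)C(C)(C)C)C=C=C)O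
F4 | step 6 | (5R)-5-(2-hydroxyethyl)-2,2,5-trimethyl-1,3-dioxolan-4-one | O=C1[C@@](C)(CCO)OC(C)(C)O1
F5 | step 6 | 2-[(4R)-2,2,4-trimethyl-5-oxo-1,3-dioxolan-4-yl]acetaldehyde | O=C1[C@@](C)(CC=O)OC(C)(C)O1
F6 | step 6 | (5R)-5-[(2S)-2-hydroxypenta-3,4-dien-1-yl]-2,2,5-trimethyl-1,3-dioxolan-4-one | O=C1[C@@](C)(C[C@H](O)C=C=C)OC(C)(C)O1
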